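## The problem

Target 13, 2,3,5-tribromo-6-(2-bromophenoxy)phenol, is two benzene rings joined through a single ether oxygen and has no stereocenter, so the problem is one of regiochemistry on ring A; ring B is an ordinary 2-bromophenyl group. Ring A is pentasubstituted in a fixed order: C1 OH, C2 Br, C3 Br, C4 H, C5 Br, C6 O-aryl. The position para to the hydroxyl, C4, is free while both meta positions, C3 and C5, carry bromine, which runs against the directing effect of the hydroxyl, so bromination of a preformed catechol monoaryl ether cannot give this pattern. The ether oxygen on C6 sits between C1–OH and C5–Br, so a metal-mediated C–O coupling on ring A would be hindered on both sides and would have to choose among several C–Br bonds. Four aryl C–Br bonds exclude organolithium reagents, hydrogenolysis and zerovalent palladium or nickel, and the free phenol is best released late. Any stereocenters made on the way are transient; they control nothing in the target and need only be compatible with aromatization. The feature that opens the route is that the run C5(Br)–C4(H)–C3(Br)–C2 of ring A is the run C3–C4–C5–C6 of 3,5-dibromo-2H-pyran-2-one 2, while C6 and C1 are two neighbouring oxygen-bearing carbons, that is, a cis-1,2-dioxygenated alkene whose oxygens can be differentiated as aryl ether and ester before the ring exists. C2, the one carbon the pyrone delivers as C–H, is ortho to the hydroxyl and can be brominated last under its direction.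

## Retrosynthesis

13 to 12 (C2–Br). The C2–Br bond is cut first, giving 3,5-dibromo-2-(2-bromophenoxy)phenol 12. C2 is the only free position ortho to the hydroxyl, so amine-mediated ortho-bromination can address it. Carrying this bromine through the ring construction would need a 6-bromopyrone and would put bromine on the acetal-type bridgehead of the cycloadduct. The forward step must prefer C2 over C4 (para to OH, flanked by two bromines) and over ring B.

12 to 10 to 9 (aromatization). Phenol 12 is the enol of dienone 11, which is the oxidation product of the secondary dienol 10; dienol 10 comes from acetate 9 by ester cleavage. Aromatizing by oxidation of the C1 carbinol is preferred to hydride abstraction from 9, which is slowed by two vinylic bromines, and to elimination, which would remove one of the two oxygens. No skeletal bond is cut. The forward steps must free and oxidize the alcohol without acid- or base-induced loss of acetic acid or 2-bromophenol.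

9 to 2 + 7 (key disconnection). Diene 9 is opened across C5–C6 and C1–C2. Putting CO2 back between the former pyrone C3 and C6 gives the bridged lactone 8, the Diels–Alder adduct of pyrone 2 and (Z)-2-(2-bromophenoxy)vinyl acetate 7. This one cut removes the whole of ring A, puts Br, H, Br in their places, and leaves the aryl ether bond to be made on a simple phenol. The forward reaction must bond the aryloxy-bearing carbon to brominated pyrone C3 and the acetoxy-bearing carbon to C6, and diene 9 must survive the temperature of CO2 loss.

7 to 6 to 5 to 3 + 4. The enol ester O–acyl bond is cut to give 2-(2-bromophenoxy)acetaldehyde 6, which is unmasked from acetal 5. The ArO–CH2 bond of 5 is cut to 2-bromophenol 3 and bromoacetaldehyde diethyl acetal 4. The ether is thus formed by a Williamson reaction at an sp3 carbon on an unhindered phenol. The forward sequence must give the Z enol acetate.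

2 to 1. Pyrone 2 is traced to coumalic acid 1 by cutting the C5–Br bond back to the carboxyl group and the C3–Br bond back to C–H, a one-pot bromodecarboxylation and bromination.

## Roads not taken

Alternative 1: Ring B, not ring A, is built by cycloaddition.
- Cut and key step: 2H-pyran-2-one A3 and the silylated alkynyl ether of ring A, trimethyl[(3,4,6-tribromo-2-methoxyphenoxy)ethynyl]silane A2, would react on heating by Diels–Alder addition across pyrone C3 and C6 and decarboxylative cycloreversion. The product would be trimethyl[2-(3,4,6-tribromo-2-methoxyphenoxy)phenyl]silane A1. Ipso-bromodesilylation of A1 and O-demethylation would finish.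
- Merits: the alkyne partner gives the arene directly with no dihydroarene to protect, the unsubstituted pyrone A3 poses no regiochemical question, and the silicon of A1 fixes the ring B bromine ortho to oxygen with certainty.
- Weak points: A2 must be made from the hindered, electron-poor 3,4,6-tribromo-2-methoxyphenol A4, and the usual route to aryl alkynyl ethers uses two equivalents of an alkyllithium, which three aryl bromides will not tolerate. A3 is a sluggish diene and needs temperatures at which ynol ethers are fragile. A4 itself is not accessible by simple bromination, since 2-methoxyphenol A5 is expected to brominate ortho and para to the hydroxyl and para to the methoxy group, not at C3 of A5.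
- Comparison: this road is better in the robustness of arene formation and in the certainty of its last bromination. The chosen plan sets against this that its cycloaddition builds the difficult ring and its bromine pattern, not the ring that can be bought as phenol 3, and that no organolithium comes near an aryl bromide.

Alternative 2: Both C–O bonds of ring A are made at once on an existing ring.
- Cut and key step: toluene dioxygenase in recombinant whole cells would cis-dihydroxylate the C4–C5 bond of 1,3-dibromobenzene A7 to give (1S,2S)-3,5-dibromocyclohexa-3,5-diene-1,2-diol A6. The hydroxyl of A6 next to the C–Br carbon would then have to be arylated, the other oxidized to aromatize, and C2 brominated.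
- Merits: one step from the commodity arene A7 to a ring with Br, H, Br and both oxygens in place, no hot extrusion step, and the same late stage as the chosen plan.
- Weak points: the two secondary allylic hydroxyls of A6 are nearly equivalent and must be told apart. An sp3 C–O–aryl bond must then be made on an acid-labile diene diol with an unactivated 2-bromophenyl partner: nucleophilic aromatic substitution is not available, copper or palladium coupling meets vinyl and aryl bromides, and a Mitsunobu reaction with phenol 3 risks allylic transposition and elimination. The enantiopurity bought by the enzyme is discarded, and acceptance of the meta-dihalobenzene A7 and fermentation capacity are further conditions.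
- Comparison: this road reaches the oxygenated ring A core in one step, against five for diene 9, and is better there. The chosen plan sets against this that its two oxygens arrive already differentiated and that its aryl ether is made before the ring exists.

Alternative 3: Ring B is not built but functionalized through an aryne.
- Cut and key step: fluoride would release benzyne A11 from 2-(trimethylsilyl)phenyl trifluoromethanesulfonate A9. The potassium phenoxide of A4 would add to one carbon of A11 and the carbanion so formed would take bromine from bromopentafluorobenzene A10, giving 1,2,5-tribromo-4-(2-bromophenoxy)-3-methoxybenzene A8. O-Demethylation of A8 would complete the synthesis.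
- Merits: the C–O and C–Br bonds of ring B form in one mild step with a guaranteed 1,2-relationship, the route is convergent, and only one step follows the key step.
- Weak points: the phenoxide of A4 is hindered and weakly nucleophilic. The carbanion can be protonated, or can take bromine from the C–Br bonds of ring A instead of from A10. A9 is costly but available; the real obstacle is that the plan presupposes A4, whose bromine pattern is the actual difficulty.
- Comparison: with A4 in hand this road would be shorter and milder than the chosen one and has no labile intermediate. The chosen plan sets against this that it constructs the contested pattern of ring A from the pyrone, and it pays with a thermally delicate diene and a late ortho-bromination.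

Key step: step 5

Assumption: compounds 8 to 11 are racemic and one enantiomer is drawn. Lactone 8 is drawn as the endo adduct (both oxygen substituents syn to the alkene bridge); the endo/exo ratio does not matter because both isomers lose CO2 to the same diene 9.

## Route

Step 1
Reactants: 1 coumalic acid (2-oxo-2H-pyran-5-carboxylic acid)
Product: 2 3,5-dibromo-2H-pyran-2-one
Conditions: NBS (2.5 equiv), LiOAc (0.2 equiv), MeCN–H2O (9:1), rt
Reagents that add atoms: N-bromosuccinimide, O=C1CCC(=O)N1Br
Why: Electrophilic bromination at C3 and ipso-bromodecarboxylation at C5 (Hunsdiecker-type halodecarboxylation of a vinylogous carboxylic acid), a known one-pot entry to this pyrone; the acetate keeps the carboxylate available for ipso attack.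

Step 2
Reactants: 3 2-bromophenol; 4 bromoacetaldehyde diethyl acetal (2-bromo-1,1-diethoxyethane)
Product: 5 1-bromo-2-(2,2-diethoxyethoxy)benzene
Conditions: K2CO3, DMF, 140 °C
Reagents that add atoms: none
Why: Williamson ether synthesis; the β-dialkoxy bromide is a slow electrophile, hence the polar aprotic solvent and heat, and the aryl C–Br bond is inert under these conditions.

Step 3
Reactants: 5 1-bromo-2-(2,2-diethoxyethoxy)benzene
Product: 6 2-(2-bromophenoxy)acetaldehyde
Conditions: 2 M HCl, THF, 60 °C
Reagents that add atoms: water, O
Why: Acid-catalysed acetal hydrolysis; the aryl alkyl ether and the aryl bromide are stable to dilute acid, and the aldehyde is used crude because it hydrates and oligomerizes on storage.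

Step 4
Reactants: 6 2-(2-bromophenoxy)acetaldehyde
Product: 7 (Z)-2-(2-bromophenoxy)vinyl acetate
Conditions: Ac2O, Et3N, DMAP (cat.), THF, 50 °C
Reagents that add atoms: acetic anhydride, CC(=O)OC(C)=O
Why: Enol ester formation by amine-mediated enolization and O-acetylation; the aryloxy group makes the α-hydrogens acidic enough for triethylamine, and the cis (Z) isomer should predominate as is usual for 1,2-dioxygenated alkenes, any E isomer being removed by chromatography.

Step 5
Reactants: 2 3,5-dibromo-2H-pyran-2-one; 7 (Z)-2-(2-bromophenoxy)vinyl acetate (2 equiv)
Product: 9 cis-3,5-dibromo-6-(2-bromophenoxy)cyclohexa-2,4-dien-1-yl acetate (racemic), via bridged bicyclic lactone 8 (not isolated)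
Conditions: PhMe, BHT (cat.), sealed tube, 100 °C, then 130 °C (−CO2)
Reagents that add atoms: none
Why: The electron-poor pyrone 2 is the diene in an inverse-electron-demand Diels–Alder reaction across C3 and C6 with the electron-rich alkene 7; bonding is asynchronous, the acetoxy-bearing carbon (β to the stronger aryloxy donor) attacking electrophilic C6 while the aryloxy-bearing carbon bonds to brominated C3. The bridged lactone 8 then loses CO2 by retro-Diels–Alder fragmentation at the higher temperature to give diene 9. The closest known reactions are the cycloadditions of 3,5-dibromo-2-pyrone with enol ethers and other donor alkenes, which place the donor-bearing carbon next to the brominated bridgehead, and the thermal loss of CO2 from 2-pyrone cycloadducts to give cyclohexa-1,3-dienes; an alkene carrying two different oxygen donors extends the substrate only. Ring A closes as a six-membered carbocycle by intermolecular [4+2] cycloaddition, C5–C6 and C1–C2 forming in the same event. The stereocenters C1 and C6 are set cis by suprafacial addition to the Z alkene, so the alkene geometry controls them, and endo and exo adducts converge on the same racemic diene. The step needs regioselectivity, which rests on the donor gap between aryloxy and acetoxy, and it needs the diene to survive: in the cis isomer neither oxygen has a syn hydrogen on the neighbouring sp3 carbon, so thermal syn-elimination is closed, and acid-free conditions suppress ionization.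

Step 6
Reactants: 9 cis-3,5-dibromo-6-(2-bromophenoxy)cyclohexa-2,4-dien-1-yl acetate
Product: 10 cis-3,5-dibromo-6-(2-bromophenoxy)cyclohexa-2,4-dien-1-ol (racemic)
Conditions: K2CO3 (0.2 equiv), MeOH, 0 °C
Reagents that add atoms: none
Why: Carbonate-catalysed transesterification (Zemplén-type methanolysis) removes the acetyl group at its carbonyl carbon and touches neither stereocenter; low temperature and a weak catalytic base let acyl transfer outrun anti-elimination, as in the methanolysis of esters of arene dihydrodiols.

Step 7
Reactants: 10 cis-3,5-dibromo-6-(2-bromophenoxy)cyclohexa-2,4-dien-1-ol
Product: 12 3,5-dibromo-2-(2-bromophenoxy)phenol, via dienone 11 (not isolated)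
Conditions: activated MnO2 (excess), CH2Cl2, rt
Reagents that add atoms: none
Why: Allylic alcohol oxidation gives the 2,4-dienone 11, which has a hydrogen at C6 and tautomerizes at once to the phenol (keto–enol tautomerism driven by aromatization); both stereocenters are erased, and the neutral heterogeneous oxidant avoids the acid that would dehydrate the dienol.

Step 8
Reactants: 12 3,5-dibromo-2-(2-bromophenoxy)phenol
Product: 13 2,3,5-tribromo-6-(2-bromophenoxy)phenol
Conditions: NBS (1.05 equiv), i-Pr2NH (0.1 equiv), CH2Cl2, 0 °C to rt
Reagents that add atoms: N-bromosuccinimide, O=C1CCC(=O)N1Br
Why: Amine-mediated ortho-selective electrophilic bromination of a phenol: the N-bromoamine formed in the flask delivers bromine within a hydrogen-bonded complex to C2, the only free ortho position; C4 is flanked by two bromines and ring B is only ether-activated, so both should react more slowly.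

## Compound list

1 | coumalic acid (2-oxo-2H-pyran-5-carboxylic acid) | O=C(O)C1=COC(=O)C=C1 | starting material
2 | 3,5-dibromo-2H-pyran-2-one | O=C1OC=C(Br)C=C1Br | intermediate
3 | 2-bromophenol | Oc1ccccc1Br | starting material
4 | bromoacetaldehyde diethyl acetal (2-bromo-1,1-diethoxyethane) | CCOC(CBr)OCC | starting material
5 | 1-bromo-2-(2,2-diethoxyethoxy)benzene | CCOC(COc1ccccc1Br)OCC | intermediate
6 | 2-(2-bromophenoxy)acetaldehyde | O=CCOc1ccccc1Br | intermediate
7 | (Z)-2-(2-bromophenoxy)vinyl acetate | CC(=O)O/C=C\Oc1ccccc1Br | intermediate
8 | 4,7-dibromo-5-(2-bromophenoxy)-3-oxo-2-oxabicyclo[2.2.2]oct-7-en-6-yl acetate (bridged lactone; racemic, endo adduct drawn; not isolated) | O=C1O[C@@H]2[C@@H](OC(C)=O)[C@@H](Oc3ccccc3Br)[C@@]1(Br)C=C2Br | intermediate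
9 | cis-3,5-dibromo-6-(2-bromophenoxy)cyclohexa-2,4-dien-1-yl acetate (racemic) | CC(=O)O[C@@H]1C=C(Br)C=C(Br)[C@@H]1Oc1ccccc1Br | intermediate
10 | cis-3,5-dibromo-6-(2-bromophenoxy)cyclohexa-2,4-dien-1-ol (racemic) | O[C@@H]1C=C(Br)C=C(Br)[C@@H]1Oc1ccccc1Br | intermediate
11 | 3,5-dibromo-6-(2-bromophenoxy)cyclohexa-2,4-dien-1-one (racemic; not isolated) | O=C1C=C(Br)C=C(Br)[C@@H]1Oc1ccccc1Br | intermediate
12 | 3,5-dibromo-2-(2-bromophenoxy)phenol | Oc1cc(Br)cc(Br)c1Oc1ccccc1Br | intermediate
13 | 2,3,5-tribromo-6-(2-bromophenoxy)phenol | Oc1c(Br)c(Br)cc(Br)c1Oc1ccccc1Br | target

## Step count and risks

Total step count: 8. Longest linear sequence: 7 steps (steps 2 to 8, from 2-bromophenol 3); the pyrone branch adds step 1.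

Step 5 (key step). The doubly donor-substituted cis-alkene is a slow dienophile. The temperature needed for cycloaddition and CO2 loss may therefore also drive loss of acetic acid or of 2-bromophenol from the dihydroarene, which would aromatize the ring with one oxygen missing. Regiochemistry may also leak, because acetoxy is still a donor. Fallback: ring A is then made without the cycloaddition, setting out from 2-bromophenol 3. Nucleophilic aromatic substitution on commercial 3,5-dibromo-2-fluorobenzaldehyde (K2CO3, DMF, 90 °C) should give 3,5-dibromo-2-(2-bromophenoxy)benzaldehyde F1, the fluorine being activated by the ortho formyl group. Baeyer–Villiger oxidation with 3-chloroperbenzoic acid, with migration of the ortho-aryloxy-substituted ring, should give 3,5-dibromo-2-(2-bromophenoxy)phenyl formate F2. Methanolysis (K2CO3, MeOH) then comes back to the route at phenol 12.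

Step 4. Self-aldol condensation of the unhindered aldehyde under amine base may compete with O-acetylation, and control of alkene geometry may be incomplete. Fallback, from aldehyde 6: enolization and acylation are separated. Soft silylation (Me3SiCl, NaI, Et3N, MeCN) should give (Z)-[2-(2-bromophenoxy)ethenyloxy]trimethylsilane F3, which can be purified. KOtBu in THF at −78 °C then cleaves the silyl group and releases potassium (Z)-2-(2-bromophenoxy)ethen-1-olate F4 with retention of geometry. O-Acetylation of this enolate with Ac2O comes back to the route at enol acetate 7.

Step 6. Base-induced anti-elimination may aromatize the ring with loss of one oxygen before the ester is cleaved: H6 is trans to the acetate, and H1 is trans to the aryloxy group. Fallback, from diene 9: the order of events is reversed. DDQ in benzene at 60 to 80 °C abstracts hydride from C6–H (α to the aryloxy oxygen) and the cation loses the C1 proton, giving 3,5-dibromo-2-(2-bromophenoxy)phenyl acetate F5. This aryl acetate has no elimination channel, and its methanolysis (K2CO3, MeOH) comes back to the route at phenol 12, bypassing dienol 10 and dienone 11.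

Step 8. Site selectivity may be poor: bromination para to the hydroxyl at C4, on ring B para to the ether oxygen, or twice. Fallback, from phenol 12: the hydroxyl is turned into a directing group for C–H activation. Me2NCOCl and K2CO3 in MeCN give 3,5-dibromo-2-(2-bromophenoxy)phenyl dimethylcarbamate F6, whose only ortho C–H is C2. Pd(OAc)2-catalysed, carbamate-directed ortho-bromination with NBS and TsOH in 1,2-dichloroethane should give 2,3,5-tribromo-6-(2-bromophenoxy)phenyl dimethylcarbamate F7; the catalyst cycles between divalent and tetravalent palladium and never becomes zerovalent, so the aryl bromides are not at risk. KOH in aqueous EtOH at reflux cleaves the carbamate and comes back to the route at target 13.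

## Further compounds

F1 | step 5 | 3,5-dibromo-2-(2-bromophenoxy)benzaldehyde | O=Cc1cc(Br)cc(Br)c1Oc1ccccc1Br
F2 | step 5 | 3,5-dibromo-2-(2-bromophenoxy)phenyl formate | O=COc1cc(Br)cc(Br)c1Oc1ccccc1Br
F3 | step 4 | (Z)-[2-(2-bromophenoxy)ethenyloxy]trimethylsilane | C[Si](C)(C)O/C=C\Oc1ccccc1Br
F4 | step 4 | potassium (Z)-2-(2-bromophenoxy)ethen-1-olate | [K+].[O-]/C=C\Oc1ccccc1Br
F5 | step 6 | 3,5-dibromo-2-(2-bromophenoxy)phenyl acetate | CC(=O)Oc1cc(Br)cc(Br)c1Oc1ccccc1Br
F6 | step 8 | 3,5-dibromo-2-(2-bromophenoxy)phenyl dimethylcarbamate | CN(C)C(=O)Oc1cc(Br)cc(Br)c1Oc1ccccc1Br
F7 | step 8 | 2,3,5-tribromo-6-(2-bromophenoxy)phenyl dimethylcarbamate | CN(C)C(=O)Oc1c(Br)c(Br)cc(Br)c1Oc1ccccc1Br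
A1 | alternative 1 | trimethyl[2-(3,4,6-tribromo-2-methoxyphenoxy)phenyl]silane | COc1c(Br)c(Br)cc(Br)c1Oc1ccccc1[Si](C)(C)C
A2 | alternative 1 | trimethyl[(3,4,6-tribromo-2-methoxyphenoxy)ethynyl]silane | COc1c(Br)c(Br)cc(Br)c1OC#C[Si](C)(C)C
A3 | alternative 1 | 2H-pyran-2-one | O=C1C=CC=CO1
A4 | alternative 1 | 3,4,6-tribromo-2-methoxyphenol | COc1c(Br)c(Br)cc(Br)c1O
A5 | alternative 1 | 2-methoxyphenol | COc1ccccc1O
A6 | alternative 2 | (1S,2S)-3,5-dibromocyclohexa-3,5-diene-1,2-diol | O[C@H]1C=C(Br)C=C(Br)[C@H]1O
A7 | alternative 2 | 1,3-dibromobenzene | Brc1cccc(Br)c1
A8 | alternative 3 | 1,2,5-tribromo-4-(2-bromophenoxy)-3-methoxybenzene | COc1c(Br)c(Br)cc(Br)c1Oc1ccccc1Br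
A9 | alternative 3 | 2-(trimethylsilyl)phenyl trifluoromethanesulfonate | C[Si](C)(C)c1ccccc1OS(=O)(=O)C(F)(F)F
A10 | alternative 3 | bromopentafluorobenzene | Fc1c(F)c(F)c(Br)c(F)c1F
A11 | alternative 3 | benzyne (1,2-didehydrobenzene) | C1#CC=CC=C1
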